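X is the catalyst that destroys Z, and Q is the feed that makes it, so each flask is a tank filled by one first-order process and drained by another.

    X + Z → X + G (k1 = 1.15 L mol⁻¹ s⁻¹, Ea1 = 61.0 kJ mol⁻¹)
    X + E ⇌ X.E (K2 = 120 L mol⁻¹, k2 = 1.41 L mol⁻¹ s⁻¹, Ea2 = 61.0 kJ mol⁻¹, ΔH2 = −62.0 kJ mol⁻¹)
    Q → Z (k3 = 0.167 s⁻¹, Ea3 = 88.0 kJ mol⁻¹)
    (constants at 60 °C)

all flasks: Q 0.050 M; X 1.6 mM; E 7.2 mM; time 15 min
- east: temperature 10 °C
- south-west: temperature 60 °C
- south-east: temperature 35 °C
- north: temperature 85 °C

- which flask leads in amount of Z, in percent of the Q charged ("all alike" within 1.5 percentage points) (east / south-west / south-east / north / all alike)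
- how much Z is there at the end, in percent of the Q charged: east
- how much Z is there at the end, in percent of the Q charged: south-west
- how much Z is there at the end, in percent of the Q charged: south-east
- how much Z is there at the end, in percent of the Q charged: north

- constants are those at 60 °C; use the activation energies and enthalpies for any other temperature

I reckon with two times. The fill time is the lifetime of Q, one over the constant of Q → Z. The drain time is the pseudo-first-order lifetime of Z, one over the constant of X + Z times the free X. In north, with binding at equilibrium and E at its charge, the free share of X is 84.7%, so the drain time is 2.30 min, against a fill time of 0.652 s. The run is therefore 6.52 drain times, and north keeps 0.147% of the charge as Z.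

In east the fill time 27.3 min is longer than the run, so only 42.3% is filled, while the drain time, even with X all free, is 442 min. South-west, with binding at equilibrium and the E that X takes up counted, has a free share of X of 56.2%, so a drain time of 16.1 min, and keeps 39.4%.

In south-east I cannot say how far binding gets during the run. X all free gives a drain time of 54.1 min and 75.8% kept, while the binding constant there, 738 L mol⁻¹, with the E taken up counted, gives an equilibrium free share of 18.7% and 94.9% kept. Even the lower figure puts south-east ahead of the other flasks.

The forecast also names south-east, with 41.7% in east, 38.4% in south-west, 87.4% in south-east and 0.15% in north, on the ground that “the hot flasks lose it to X-catalysed consumption”. Its south-east is one number inside my bracket, and its south-west stands lower than mine.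

The simulation puts south-east ahead, with 41.6% in east, 38.5% in south-west, 87.3% in south-east and 0.142% in north. Now take a neighbour of north with X cut to 6.4 × 10⁻⁴ M. The drain time stretches with the charge to 5.75 min, so the run is 2.61 drain times and I reckon 7.35% kept. In that neighbour, X stands 84.8% free after 15.0 min, G holds 92.7%, and Z holds 7.33%.

(All constants are those of an exercise, and the outcome is calculated.)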